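In moles per litre of starting volume I charged 0.024 M of free monomer, dosed over 12 min, against 48 µM of initiator; dusk ran 2.0 h and winter 3.0 h.

common to all: free monomer 0.024 M (fed, over 12 min); initiator 48 µM

| flask | time | remark |
|---|---|---|
| dusk | 2.0 h | the fed solution adds 0.10 times the starting volume |
| winter | 3.0 h | the fed solution adds 0.10 times the starting volume |

    initiator → 2 initiating radical (k1 = 0.0414 min⁻¹)
    free monomer + initiating radical → growing radical + monomer in chains (k2 = 5.08 × 10⁵ M⁻¹ s⁻¹)
    free monomer + growing radical → monomer in chains + growing radical, rate k3*[growing radical]*[free monomer] (k3 = 1.41 × 10⁵ M⁻¹ min⁻¹)
    2 growing radical → dead chain (k4 = 5 × 10⁷ M⁻¹ s⁻¹)

- a doubled species enters its step squared and goes two at a time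
- charges are per starting volume, the dose included; the dosed solution carries all of it
- the average divides the monomer in chains by the number of chains, living and dead together; two radicals that join make one chain
- run time (dusk): 2.0 h

- which of the two ends with the longer chains by the average number of monomer units in a chain (living and dead chains, two that joined counted as one) ("neither" if they lie within 10%) (dusk / winter / neither)
- average number of monomer units in a chain (living and dead chains, two that joined counted as one) at the end, dusk
- average number of monomer units in a chain (living and dead chains, two that joined counted as one) at the end, winter

1. I reckoned by one quantity, the offer: free monomer charged per initiator charged, 500. One initiator gives two radicals, and two radicals that join make one chain, so I took the length as the offer times the part of the free monomer reacted, divided by the part of the initiator used.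

2. The initiator's half-life of 0.28 h is far shorter than the 2.0 h of dusk, so I expected 0.696% of it left at the end of dusk and 0.0580% at the end of winter (dead-end polymerisation, in the usual term).

3. Taking radicals to be made as fast as they joined, and counting the initiator in the full volume, I put growing radical near 2.45 × 10⁻⁸ M at first and let it fall with the square root of the initiator. Summed over the whole decay of the initiator, that gave a reckoned exponent of 0.167 for the loss of free monomer. Cut off at each end time, with the dosing time at 0.5 weight, it gave 12.6% reacted in dusk and 13.5% in winter.

4. I committed to 63.5 for dusk and 67.4 for winter, which are 6.14% apart, less than the 10% band: neither. I left word not to touch the charges, since a changed charge moves the offer.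

5. The forecast stood above mine: neither, with 65 for dusk and 69 for winter, on the ground that “The extra hour adds only a few percent more monomer to the chains”.

The simulation gave neither, with 65.1 for dusk and 69.0 for winter. At 2.00 h dusk held 87.1% of its free monomer and 0.696% of its initiator. The neighbour of dusk, charged with 0.060 M of free monomer, has an offer of 1250. It kept 87.3% of its free monomer and 0.70% of its initiator, so the offer times the part of the free monomer reacted, divided by the part of the initiator used, is 160. That neighbour flask ended with an average length of 160.

The constants stand for no real mixture; the flask was simulated.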